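**Minutes: six flasks, one charge of starting material**

Grey cannot hold more target than its coupling partner can make: with 6.00 mM of partner on 41 mM of starting material, and one partner to each target, the ceiling is 14.6% of the starting material charged.

in all of them: starting material 41 mM
- winter: coupling partner 7.7 mM; run made earlier
- midnight: coupling partner 120 mM; run made earlier
- teal: coupling partner 24.6 mM; time 50 min
- amber: coupling partner 50.0 mM; time 50 min
- grey: coupling partner 6.00 mM; time 50 min
- red: coupling partner 8.00 mM; time 50 min
- violet: coupling partner 15.0 mM; time 50 min
- green: coupling partner 80.0 mM; time 50 min

| run | time / min | target / % | starting material / % |
|---|---|---|---|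
| winter | 5.00 | 16 | 61 |
| winter | 10.0 | 18 | 47 |
| winter | 15.0 | 14 | 37 |
| winter | 20.0 | 16 | 29 |
| winter | 25.0 | 15 | 21 |
| midnight | 5.00 | 94 | 3 |
| midnight | 10.0 | 91 | 2 |
| midnight | 15.0 | 87 | 0 |
| midnight | 20.0 | 88 | 1 |
| midnight | 25.0 | 91 | 0 |

(readings scatter by 2 percentage points)



- the flasks put in order of amount of target, in percent of the starting material charged, best first, at 50 min (teal / amber / grey / red / violet / green)
- the same order at 5.0 min (teal / amber / grey / red / violet / green)
- the amount of target, in percent of the starting material charged of the flask you put first, at 50 min
- the amount of target, in percent of the starting material charged of the flask you put last, at 50 min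

The analyst opened with the winter run, where partner is the limiting reagent. Its target reads flat from 5.00 min to 25.0 min, while its starting material falls from 61% to 21%. Target averages 15.8%, under that run's ceiling of 18.8%. She therefore proposed one number, 84.1%: the capture f, the target found as a share of the ceiling set by the partner charge.

The process lead objected that f rests on a single run whose readings each carry 2 percentage points. He asked her to go round once more with the first answer, the bare ceiling. She put grey's ceiling back through f and got 12.3%, which she took as her own figure for the last flask. He added that f says nothing about green, which has more partner than starting material, so that its ceiling is set by the starting material.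

The forecaster then gave green > amber > teal > violet > red > grey at 50 min and green > amber > teal > violet > red > grey at 5.0 min, with 87% for the first flask and 12.3% for the last. His grounds were that “coupling is fast and partner-limited, and the target is stable”.

**Result**

    starting material + coupling partner → target (k = 9.20 L mol⁻¹ min⁻¹)
    starting material → side product A (k = 0.0150 min⁻¹)
    2 starting material → side product B (k = 0.850 L mol⁻¹ min⁻¹)
    target ⇌ isomer of the product (K = 1.50, k = 0.00360 min⁻¹)

Grey gives 12.5% against the reckoned 12.3%, and grey's neighbour with 10 mM of coupling partner, reckoned by f at 20.5%, gives 20.8%. Both orders come out as green > amber > teal > violet > red > grey and green > amber > teal > violet > red > grey, but green gives 78.3% against the forecast's 87%. In green, the half-life of target going to isomer of the product, forward step alone, is 190 min, long against 50 min. Even so, green's target goes from 84.4% at 5.00 min to 78.3% at 50.0 min, when isomer of the product stands at 13.9%.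

The earlier runs and the new flask are calculated for substances that don't exist; noise was put on by code.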